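**Retrosynthetic overview**
1. Target 18 ⇐ chelation-controlled O8-demethylation of 17 ⇐ ring B closed last by intramolecular Friedel–Crafts (Claisen-type) C-acylation of ring A by the arylacetic acid arm of 15.
2. Oxazolidine ⇐ formal [3+2] of the ring C p-quinol 8 with 1-pyrroline (hemiaminal, 5-exo aza-Michael, dehydrogenation), mirroring the presumed biogenesis (Δ1-pyrroline capture of a hydroxylated dienone); a chiral phosphoric acid selects one quinol enantiomer and so fixes C4, and the aminal follows.
3. p-Quinol 8 ⇐ singlet-oxygen para-hydroxylative dearomatisation of the fully substituted guaiacol 6.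
4. Biaryl phenol 6 ⇐ creosol by dibromination, site-selective Suzuki coupling and Reformatsky–Negishi coupling.
5. Ring order: rings C (creosol) and A (boronic acid) are bought aromatic; the pyrrolidine is bought as pyrrolidine; the oxazolidine is formed on dearomatised ring C; ring B is formed last.

Assumption: the target is taken as the drawn 10H-9-keto tautomer, and the TRIP enantiomer matched to the (S)-quinol is the one used.
Locants: phenanthrene numbering of the target is used in the text (ring A = C4b, C5–C8, C8a; ring B adds C9, C10; ring C = C1–C4, C4a, C10a; C4 = quaternary C–O carbon; C2' = aminal carbon). In the systematic names of 13–16 these two atoms are 4a and 3a.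

**Step 1**
Reactants: 1 2-methoxy-4-methylphenol (creosol)
Product: 2 2,3-dibromo-6-methoxy-4-methylphenol
Conditions: Br2 (2.1 equiv), AcOH, 0 °C to rt
Reagents that add atoms: bromine, BrBr
Why: Electrophilic aromatic bromination in which the first bromine enters ortho to the hydroxyl and the second para to the methoxy group (the vanillin to 5,6-dibromovanillin pattern); no stereocentre.

**Step 2**
Reactants: 2 2,3-dibromo-6-methoxy-4-methylphenol; 3 3,5-dimethoxyphenylboronic acid
Product: 4 2-bromo-3-(3,5-dimethoxyphenyl)-6-methoxy-4-methylphenol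
Conditions: 3 (1.05 equiv), Pd(PPh3)4 (3 mol%), K2CO3, dioxane/H2O, 80 °C
Reagents that add atoms: 3,5-dimethoxyphenylboronic acid (3), OB(O)c1cc(OC)cc(OC)c1
Why: Suzuki–Miyaura coupling made site-selective by the phenoxide formed under base, which enriches the ortho C–Br and slows its oxidative addition to zerovalent palladium, so the bromide meta to O− couples first.

**Step 3**
Reactants: 4 2-bromo-3-(3,5-dimethoxyphenyl)-6-methoxy-4-methylphenol; 5 (2-ethoxy-2-oxoethyl)zinc bromide (BrZnCH2CO2Et)
Product: 6 ethyl 2-[2-(3,5-dimethoxyphenyl)-6-hydroxy-5-methoxy-3-methylphenyl]acetate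
Conditions: 5 (3 equiv), Pd(dba)2 (5 mol%), Q-phos [1,2,3,4,5-pentaphenyl-1'-(di-tert-butylphosphino)ferrocene] (5 mol%), THF, 60 °C; aq. NH4Cl
Reagents that add atoms: (2-ethoxy-2-oxoethyl)zinc bromide (5), CCOC(=O)C[Zn]Br
Why: Negishi-type α-arylation of a Reformatsky zinc ester enolate under near-neutral conditions, which tolerates the phenol (one equivalent of 5 is spent as its zinc phenoxide) and, with a bulky monophosphine, a di-ortho-substituted aryl bromide.

**Step 4**
Reactants: 6 ethyl 2-[2-(3,5-dimethoxyphenyl)-6-hydroxy-5-methoxy-3-methylphenyl]acetate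
Product: 8 ethyl 2-[2-(3,5-dimethoxyphenyl)-3-hydroxy-5-methoxy-3-methyl-6-oxocyclohexa-1,4-dien-1-yl]acetate (racemic p-quinol), via hydroperoxide 7 (not isolated)
Conditions: KHSO5 as Oxone (2KHSO5·KHSO4·K2SO4), NaHCO3, MeCN/H2O, rt; then Me2S
Reagents that add atoms: potassium peroxymonosulfate (oxidant of Oxone), [K+].[O-]S(=O)(=O)OO
Why: Hydroxylative dearomatisation by singlet oxygen from Oxone/bicarbonate, a formal [4+2] addition across C1/C4 that gives the para-hydroperoxide and avoids the ipso-methoxy attack that trivalent-iodine oxidants show with guaiacols, followed by O–O reduction with Me2S; C4 is formed racemic here and selected in step 6.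

**Step 5**
Reactants: 9 pyrrolidine
Product: 11 1-pyrroline (3,4-dihydro-2H-pyrrole), via N-chloropyrrolidine 10 (not isolated)
Conditions: N-chlorosuccinimide, Et2O, 0 °C; then KOH, MeOH, reflux; used at once as a titrated solution
Reagents that add atoms: none
Why: N-chlorination followed by base-induced dehydrochlorination (1,2-elimination) gives the cyclic imine, which is used directly because it trimerises on storage.

**Step 6**
Reactants: 8 racemic p-quinol; 11 1-pyrroline
Product: 14 ethyl 2-[(3aS,4aR)-5-(3,5-dimethoxyphenyl)-8-methoxy-4a-methyl-7-oxo-1,2,3,3a,4a,7-hexahydropyrrolo[2,1-b][1,3]benzoxazol-6-yl]acetate, via hemiaminal ether 12 (not isolated), via amino ketone 13 (not isolated)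
Conditions: 11 (0.55 equiv), TRIP [3,3'-bis(2,4,6-triisopropylphenyl)-1,1'-binaphthyl-2,2'-diyl hydrogen phosphate] (5 mol%, the enantiomer that delivers (3aS,4aR)-14), 4 Å sieves, toluene, −30 °C to about 50% conversion; then DDQ (2,3-dichloro-5,6-dicyano-1,4-benzoquinone, 0.55 equiv), −30 to 0 °C
Reagents that add atoms: 1-pyrroline (11), C1CC=NC1
Why: Proposed new method: the chiral phosphoric acid ion-pairs with pyrrolinium, the quinol hydroxyl adds to give hemiaminal ether 12, and the acid then steers the 5-exo aza-Michael addition of N–H to C3 (the only unblocked enone terminus), where the (S)-quinol is expected to react much faster than its antipode (kinetic resolution, at most 50% yield, (R)-8 recovered), after which DDQ abstracts hydride from the α-amino C3–H and loss of the C2 proton gives the vinylogous amide, so the quaternary carbon (4aR in 14, R at C4 of the target) is fixed by catalyst selection and the aminal carbon settles S under acid-catalysed equilibration with its hydrogen cis to the methyl; the closest known reaction types are phosphoric acid-catalysed acetalisation/hetero-Michael cascades of p-quinols with aldehydes and DDQ dehydrogenation of β-amino ketones to enaminones.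

**Step 7**
Reactants: 14 enaminone ethyl ester
Product: 15 2-[(3aS,4aR)-5-(3,5-dimethoxyphenyl)-8-methoxy-4a-methyl-7-oxo-1,2,3,3a,4a,7-hexahydropyrrolo[2,1-b][1,3]benzoxazol-6-yl]acetic acid
Conditions: LiOH, THF/H2O, 0 °C; then 1 M HCl to pH 4
Reagents that add atoms: lithium hydroxide, [Li+].[OH-]
Why: Saponification (addition–elimination at the ester carbonyl) under conditions too mild to attack the vinylogous amide or the N,O-acetal; both stereocentres are untouched.

**Step 8**
Reactants: 15 arylacetic acid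
Product: 17 O8-methyl ether of the target (ring B closed as the 10H-9-ketone; 2,6,8-trimethoxy; 4R,2'S), via mixed anhydride 16 (not isolated)
Conditions: (CF3CO)2O (3 equiv), CH2Cl2, 0 °C to rt
Reagents that add atoms: none
Why: Intramolecular Friedel–Crafts acylation via the mixed trifluoroacetic anhydride, in which the acyl carbon sits cis to ring A across the C4a=C10a double bond and attacks a ring position ortho to one methoxy group and para to the other (both ortho positions are equivalent); stereocentres untouched.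

**Step 9**
Reactants: 17 O8-methyl ether of the target
Product: 18 CNP0528850.1 (4R,2'S; 8-hydroxy-2,6-dimethoxy-4-methyl-10H-phenanthrene-1,9-dione core with N1' on C3 and C2' on the C4 oxygen; aminal H cis to the C4 methyl)
Conditions: BCl3 (2.5 equiv), CH2Cl2, −78 to −20 °C; then H2O, 0 °C
Reagents that add atoms: none
Why: Chelation-controlled demethylation in which boron bound to the C9 ketone forms a six-membered chelate with the ortho C8 methoxy oxygen and chloride removes that methyl only, sparing the C2 and C6 ethers; the stereocentres are not involved and any reversible opening of the N,O-acetal re-closes to the same cis isomer.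

**Compound list**
1 | 2-methoxy-4-methylphenol (creosol) | COc1cc(C)ccc1O | starting material
2 | 2,3-dibromo-6-methoxy-4-methylphenol | COc1cc(C)c(Br)c(Br)c1O | intermediate
3 | 3,5-dimethoxyphenylboronic acid | OB(O)c1cc(OC)cc(OC)c1 | starting material
4 | 2-bromo-3-(3,5-dimethoxyphenyl)-6-methoxy-4-methylphenol | COc1cc(C)c(-c2cc(OC)cc(OC)c2)c(Br)c1O | intermediate
5 | (2-ethoxy-2-oxoethyl)zinc bromide | CCOC(=O)C[Zn]Br | starting material
6 | ethyl 2-[2-(3,5-dimethoxyphenyl)-6-hydroxy-5-methoxy-3-methylphenyl]acetate | CCOC(=O)Cc1c(O)c(OC)cc(C)c1-c1cc(OC)cc(OC)c1 | intermediate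
7 | ethyl 2-[2-(3,5-dimethoxyphenyl)-3-hydroperoxy-5-methoxy-3-methyl-6-oxocyclohexa-1,4-dien-1-yl]acetate (racemic) | CCOC(=O)CC1=C(c2cc(OC)cc(OC)c2)C(C)(OO)C=C(OC)C1=O | intermediate
8 | ethyl 2-[2-(3,5-dimethoxyphenyl)-3-hydroxy-5-methoxy-3-methyl-6-oxocyclohexa-1,4-dien-1-yl]acetate (racemic) | CCOC(=O)CC1=C(c2cc(OC)cc(OC)c2)C(C)(O)C=C(OC)C1=O | intermediate
9 | pyrrolidine | C1CCNC1 | starting material
10 | N-chloropyrrolidine | ClN1CCCC1 | intermediate
11 | 1-pyrroline (3,4-dihydro-2H-pyrrole) | C1CC=NC1 | intermediate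
12 | ethyl 2-[(3S)-2-(3,5-dimethoxyphenyl)-5-methoxy-3-methyl-6-oxo-3-[(2S)-pyrrolidin-2-yloxy]cyclohexa-1,4-dien-1-yl]acetate | COC1=C[C@](C)(O[C@H]2CCCN2)C(c2cc(OC)cc(OC)c2)=C(CC(=O)OCC)C1=O | intermediate
13 | ethyl 2-[(3aS,4aR,8aS)-5-(3,5-dimethoxyphenyl)-8-methoxy-4a-methyl-7-oxo-1,2,3,3a,4a,7,8,8a-octahydropyrrolo[2,1-b][1,3]benzoxazol-6-yl]acetate (C8 epimers) | COC1[C@@H]2N3CCC[C@@H]3O[C@]2(C)C(c2cc(OC)cc(OC)c2)=C(CC(=O)OCC)C1=O | intermediate
14 | ethyl 2-[(3aS,4aR)-5-(3,5-dimethoxyphenyl)-8-methoxy-4a-methyl-7-oxo-1,2,3,3a,4a,7-hexahydropyrrolo[2,1-b][1,3]benzoxazol-6-yl]acetate | COC1=C2N3CCC[C@@H]3O[C@]2(C)C(c2cc(OC)cc(OC)c2)=C(CC(=O)OCC)C1=O | intermediate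
15 | 2-[(3aS,4aR)-5-(3,5-dimethoxyphenyl)-8-methoxy-4a-methyl-7-oxo-1,2,3,3a,4a,7-hexahydropyrrolo[2,1-b][1,3]benzoxazol-6-yl]acetic acid | COC1=C2N3CCC[C@@H]3O[C@]2(C)C(c2cc(OC)cc(OC)c2)=C(CC(=O)O)C1=O | intermediate
16 | mixed trifluoroacetic anhydride of 15 | COC1=C2N3CCC[C@@H]3O[C@]2(C)C(c2cc(OC)cc(OC)c2)=C(CC(=O)OC(=O)C(F)(F)F)C1=O | intermediate
17 | O8-methyl ether of the target (4R,2'S; 2,6,8-trimethoxy; ring B closed) | COC1=C2N3CCC[C@@H]3O[C@]2(C)C2=C(CC(=O)c3c(OC)cc(OC)cc32)C1=O | intermediate
18 | CNP0528850.1 (4R,2'S) | COC1=C2N3CCC[C@@H]3O[C@]2(C)C2=C(CC(=O)c3c(O)cc(OC)cc32)C1=O | target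

**Step count and risks**
Total step count: 9. Longest linear sequence: 8 steps (1 → 2 → 4 → 6 → 8 → 14 → 15 → 17 → 18); step 5 prepares the imine.

Most likely to fail, first: step 2 (site selectivity of the Suzuki coupling; the crowded coupling of step 3 shares this risk). The fallback installs the acetic acid arm first, so that only one bromide is ever present. It sets out from 1: glyoxylic acid in aqueous NaOH hydroxyalkylates the free ortho position to give 2-hydroxy-2-(2-hydroxy-3-methoxy-5-methylphenyl)acetic acid F1. SnCl2 in concentrated HCl removes the benzylic hydroxyl, and lactonisation (TsOH, toluene, reflux) gives 7-methoxy-5-methyl-1-benzofuran-2(3H)-one F2. Br2 in AcOH brominates para to the methoxy group to give 4-bromo-7-methoxy-5-methyl-1-benzofuran-2(3H)-one F3. Suzuki–Miyaura coupling with 3 (Pd(OAc)2, SPhos, K3PO4, then acid) gives 4-(3,5-dimethoxyphenyl)-7-methoxy-5-methyl-1-benzofuran-2(3H)-one F4. Ethanolysis (EtOH, catalytic NaOEt) opens the aryl lactone and the fallback comes back to the route at 6.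

Second: step 6 (enantiomer discrimination and the dehydrogenation). The fallback builds the heterocycle stepwise on the racemate and separates the enantiomers as salts. It sets out from 8: conjugate addition of 4-aminobutanal diethyl acetal at C3 followed by DDQ gives ethyl 2-[4-[(4,4-diethoxybutyl)amino]-2-(3,5-dimethoxyphenyl)-3-hydroxy-5-methoxy-3-methyl-6-oxocyclohexa-1,4-dien-1-yl]acetate F5. TsOH in wet acetone unmasks the aldehyde, which closes onto N–H and the C4 hydroxyl to give racemic ethyl 2-[5-(3,5-dimethoxyphenyl)-8-methoxy-4a-methyl-7-oxo-1,2,3,3a,4a,7-hexahydropyrrolo[2,1-b][1,3]benzoxazol-6-yl]acetate F6. LiOH gives the racemic acetic acid F7. Crystallisation with 1-phenylethylamine (the enantiomer whose salt with the wanted acid is the less soluble, chosen by trial) gives the 1-phenylethylammonium salt of the (3aS,4aR) acid F8. Acidification with HCl comes back to the route at 15.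

Third: step 8 (acid released from the anhydride may trigger dienone–phenol rearrangement or loss of the aminal). The fallback closes ring B pericyclically under basic conditions. It sets out from 15: 1-chloro-N,N,2-trimethylprop-1-en-1-amine gives the acid chloride of 15 F9. Et3N in toluene at 80 °C eliminates HCl to give the aryl vinyl ketene of 15 F10, whose 6π-electrocyclisation onto ring A and tautomerisation come back to the route at 17.

**Further compounds**
F1 | step 2 | 2-hydroxy-2-(2-hydroxy-3-methoxy-5-methylphenyl)acetic acid (racemic) | COc1cc(C)cc(C(O)C(=O)O)c1O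
F2 | step 2 | 7-methoxy-5-methyl-1-benzofuran-2(3H)-one | O=C1Cc2cc(C)cc(OC)c2O1
F3 | step 2 | 4-bromo-7-methoxy-5-methyl-1-benzofuran-2(3H)-one | O=C1Cc2c(Br)c(C)cc(OC)c2O1
F4 | step 2 | 4-(3,5-dimethoxyphenyl)-7-methoxy-5-methyl-1-benzofuran-2(3H)-one | O=C1Cc2c(-c3cc(OC)cc(OC)c3)c(C)cc(OC)c2O1
F5 | step 6 | ethyl 2-[4-[(4,4-diethoxybutyl)amino]-2-(3,5-dimethoxyphenyl)-3-hydroxy-5-methoxy-3-methyl-6-oxocyclohexa-1,4-dien-1-yl]acetate (racemic) | CCOC(=O)CC1=C(c2cc(OC)cc(OC)c2)C(C)(O)C(NCCCC(OCC)OCC)=C(OC)C1=O
F6 | step 6 | racemic ethyl 2-[5-(3,5-dimethoxyphenyl)-8-methoxy-4a-methyl-7-oxo-1,2,3,3a,4a,7-hexahydropyrrolo[2,1-b][1,3]benzoxazol-6-yl]acetate | COC1=C2N3CCCC3OC2(C)C(c2cc(OC)cc(OC)c2)=C(CC(=O)OCC)C1=O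
F7 | step 6 | racemic 2-[5-(3,5-dimethoxyphenyl)-8-methoxy-4a-methyl-7-oxo-1,2,3,3a,4a,7-hexahydropyrrolo[2,1-b][1,3]benzoxazol-6-yl]acetic acid | COC1=C2N3CCCC3OC2(C)C(c2cc(OC)cc(OC)c2)=C(CC(=O)O)C1=O
F8 | step 6 | 1-phenylethylammonium salt of the (3aS,4aR) acid 15 (one amine enantiomer, its stereocentre left unspecified in the SMILES) | COC1=C2N3CCC[C@@H]3O[C@]2(C)C(c2cc(OC)cc(OC)c2)=C(CC(=O)[O-])C1=O.CC([NH3+])c1ccccc1
F9 | step 8 | acid chloride of 15 | COC1=C2N3CCC[C@@H]3O[C@]2(C)C(c2cc(OC)cc(OC)c2)=C(CC(Cl)=O)C1=O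
F10 | step 8 | aryl vinyl ketene of 15 | COC1=C2N3CCC[C@@H]3O[C@]2(C)C(c2cc(OC)cc(OC)c2)=C(C=C=O)C1=O
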